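The numbers belong to no real substance; what happens was integrated by code.

Two hands charged equally, never interconverted and both reacted to the end cannot end unequal: each becomes its own product, so a left-handed share of 0.5 is the zero of my scale.

left-handed substrate 0.20 M; reagent 2.50 equiv; free catalyst 0.1 mol%; impurity 0.12 mM; right-handed substrate 0.20 M; time 4.0 h

    reagent + free catalyst + left-handed substrate → free catalyst + left-handed product (k1 = 513 /M²/s)
    reagent + free catalyst + right-handed substrate → free catalyst + right-handed product (k2 = 238 /M²/s)
    left-handed substrate ⇌ right-handed substrate (k3 = 0.00416 /s)
    free catalyst ⇌ dormant form (K4 = 1.62, k4 = 0.00446 /s)
    free catalyst + impurity → spent catalyst (k5 = 504 /M/s)

- free catalyst is single-handed; left-handed substrate and right-handed substrate are mirror images of each other, charged as a racemate, each of them at the stated concentration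
- the reaction counts as stopped when no species that holds the left-handed substrate and right-handed substrate together changes by six tenths of a point or more over the second half of the time
- run time (flask): 4.0 h

- which holds at 4.0 h: what has brought the reaction to rest, or that it has not come to rest (no working catalyst is left / the reagent has run out first / all of the left-handed substrate has reacted / it is still moving / forward and back rates have come level)
- left-handed product at 4.0 h, in percent of the left-handed substrate and right-handed substrate together charged
- right-handed product at 4.0 h, in percent of the left-handed substrate and right-handed substrate together charged

The reagent covers both hands, with 2.50 equiv against the 2 equivalents they need, so I expect both to react and ask about the split. The other end of the scale is the selectivity factor, 2.16, the product ratio if the hands stay level.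

The impurity removes catalyst one for one, and with the impurity held at its charge the catalyst has a half-life of 0.191 min, shorter than the 1.60 min relaxation to the dormant form. I therefore take it first, then split the survivors by 1.62, which leaves a free fraction of 15.3 % of the catalyst charged. With the reagent held at its charge, the right hand is consumed at 0.00363 /s.

My mixing number x is the interconversion constant, doubled, over that consumption constant: 2.29. Integrating the two linear rate laws to the end gives a left-to-right product ratio of s(1+x)/(s+x), where s is the selectivity factor. This ratio is 1 at x of zero and tends to s at large x. Here it is 1.60, a left-handed share of 61.5 %.

The forecast gives 52.3 % and 47.7 %, lower on the left than my share, and puts the excess down to “the small amount of right-handed substrate that interconverts before it can react”. It states that all of the left-handed substrate has reacted.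

In the flask, all of the left-handed substrate has reacted, and it holds 62.4 % of left-handed product and 37.6 % of right-handed product. Its interconversion turns over backward, right to left, at 128 % of the forward turnover.

In the neighbouring flask with 0.620 equiv of reagent, the same free fraction gives a mixing number of 9.23, greater than 1, so I expect the hands to stay nearly level and the product ratio to lie close to s, 2.16. That flask does not react to the end: its reagent, now the limiting reagent, stands at 0 % with 34.5 % of right-handed substrate left. It holds 20.8 % of left-handed product and 10.2 % of right-handed product, a ratio of 2.04.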